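Cuts (eudesmane numbering): first C5–O by a retro-Schenck ene reaction, which restores the C4=C5 alkene. Next come the O3–angeloyl, O8–acetyl and O–CH3 ester bonds, then C11=C13 and C7–C11 (back to a C8 ketone), and last C1–C10 and C2–C3 of ring A. A formyl group on C2 serves as a traceless activator.
Enabling feature: with the ene step undone, ring A is a cyclohexene whose C4=C5 double bond sits between oxygen-bearing C3 and quaternary C10. This is the retron of a [4+2] addition of a C1–C2 dienophile to a C3=C4–C5=C10 dienol silyl ether whose C5=C10 bond lies in ring B.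
Forward order: ring B is bought as a 2-methyl-4-oxocyclohexenecarboxylate, and its ketalisation locks C5=C10, C14 and a masked C8 ketone. The ester carbon becomes C4 and is extended by C15 and C3 to the (E)-dienol ether, and ring A closes in the cycloaddition with acrolein. A temporary γ-lactone ring (C7–C11–C12–O–C8) carries the side-chain work and is opened again.
Stereochemistry: C3 and C10 (absolute) come from a chiral oxazaborolidinium catalyst combined with the endo mode. O3 is trans to C14 because of the E enol ether and suprafacial addition. C7 is set by equilibration to the equatorial position, and C8 and C5 by attack of hydride and of singlet oxygen on the α face, opposite the axial C14 methyl.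

Key step: step 6

Remark on numbering: ring A = C1–C2–C3–C4–C5–C10, ring B = C5–C6–C7–C8–C9–C10, C14 = methyl on C10, C15 = carbon on C4, C11 (with C12 and C13) = side chain on C7; β is the face that carries C14, α the opposite face.
Remark on the catalyst: the prolinol-derived catalyst is used as the antipode that leaves the si face of the acrolein α-carbon open, which in the endo mode gives the 3α,10β series drawn; the two antipodes are equally available, and the sense is checked in the first run.

Step 1
Reactants: 1 ethyl 2-methyl-4-oxocyclohex-2-ene-1-carboxylate (Hagemann's ester, racemic)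
Product: 2 ethyl 7-methyl-1,4-dioxaspiro[4.5]dec-7-ene-8-carboxylate (achiral; holds C5=C10, C14, the C8 ketal and the future C4 as ester carbon)
Conditions: HOCH2CH2OH, p-TsOH·H2O (cat.), toluene, reflux, Dean–Stark trap
Reagents that add atoms: ethylene glycol, OCCO
Why: Acid-catalysed ketalisation of a conjugated enone goes through the dienol ether and leaves the double bond β,γ to the ketal carbon, a position that is here also conjugated with the ester, so the tetrasubstituted C5=C10 alkene is both the kinetic and the thermodynamic outcome and the stereocentre of racemic 1 disappears.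

Step 2
Reactants: 2 ethyl 7-methyl-1,4-dioxaspiro[4.5]dec-7-ene-8-carboxylate
Product: 4 1-(7-methyl-1,4-dioxaspiro[4.5]dec-7-en-8-yl)ethan-1-one, via Weinreb amide 3 (not isolated)
Conditions: MeNH(OMe)·HCl, i-PrMgCl, THF, −20 → 0 °C; then MeMgBr, 0 °C → rt
Reagents that add atoms: methylmagnesium bromide, C[Mg]Br; N,O-dimethylhydroxylamine hydrochloride, CNOC.Cl (its atoms stay in 3 only)
Why: Weinreb ketone synthesis in one flask: the chloromagnesium amide of MeNH(OMe) turns the ester into amide 3, and the magnesium-chelated tetrahedral adduct of 3 with MeMgBr survives until work-up, so that addition stops at the methyl ketone and the fully substituted β-carbon excludes conjugate addition.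

Step 3
Reactants: 4 1-(7-methyl-1,4-dioxaspiro[4.5]dec-7-en-8-yl)ethan-1-one
Product: 5 2-methyl-2-(7-methyl-1,4-dioxaspiro[4.5]dec-7-en-8-yl)oxirane (racemic)
Conditions: Me3SI, NaH, DMSO–THF, 0 °C → rt
Reagents that add atoms: trimethylsulfonium iodide, C[S+](C)C.[I-]
Why: Corey–Chaykovsky epoxidation: the unstabilised sulfonium ylide adds irreversibly to the carbonyl carbon and closes the oxirane by displacement of Me2S, cyclopropanation being excluded by the fully substituted β-carbon, and the new stereocentre (C4) is racemic and without consequence because it is flattened again in step 5.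

Step 4
Reactants: 5 2-methyl-2-(7-methyl-1,4-dioxaspiro[4.5]dec-7-en-8-yl)oxirane
Product: 6 2-(7-methyl-1,4-dioxaspiro[4.5]dec-7-en-8-yl)propanal (racemic, taken on without chromatography)
Conditions: MgBr2·OEt2 (20 mol %), Et2O, −10 °C
Reagents that add atoms: none
Why: Meinwald rearrangement: the mild Lewis acid opens the oxirane at its tertiary and allylic C4–O bond and a 1,2-hydride shift from C3 to C4 delivers the aldehyde, as is well known for 2-methyl-2-vinyloxiranes, while the absence of base keeps the double bond at C5=C10.

Step 5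
Reactants: 6 2-(7-methyl-1,4-dioxaspiro[4.5]dec-7-en-8-yl)propanal
Product: 7 (E)-tert-butyldimethyl{[2-(7-methyl-1,4-dioxaspiro[4.5]dec-7-en-8-yl)prop-1-en-1-yl]oxy}silane (silyloxy group trans to the ring across C3=C4)
Conditions: t-BuMe2SiOSO2CF3 (1.1 equiv), NEt3, CH2Cl2, −78 → 0 °C
Reagents that add atoms: tert-butyldimethylsilyl trifluoromethanesulfonate, CC(C)(C)[Si](C)(C)OS(=O)(=O)C(F)(F)F
Why: Soft enolisation with a silyl triflate and an amine: the only proton next to the O-silylated formyl group is H-4, which is also allylic, so the diene is formed with the ring double bond untouched, and the silyloxy group ends trans to the bulky, twisted cyclohexenyl group (E) because the Z arrangement suffers allylic 1,3-strain.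

Step 6
Reactants: 7 (E)-dienol silyl ether; 8 acrolein
Product: 9 3α-(tert-butyldimethylsilyloxy)-8,8-(ethylenedioxy)-11,12,13-trinoreudesm-4-ene-2α-carbaldehyde (10β-methyl; formyl cis to O3)
Conditions: 3,3-diphenyl-1-(2-methylphenyl)tetrahydro-1H,3H-pyrrolo[1,2-c][1,3,2]oxazaborole (20 mol %, the enantiomer that gives the drawn 3α,10β configuration) + HN(SO2CF3)2 (17 mol %), 8 (3 equiv), CH2Cl2, −78 → −40 °C
Reagents that add atoms: none
Why: Acrolein binds through oxygen to the cationic boron, held in place by a formyl C–H···O contact, and the cisoid diene adds to its open face in a concerted, suprafacial but asynchronous [4+2] cycloaddition in which the C10–C1 bond runs ahead of the C3–C2 bond. The closest known reaction type is the enantioselective Diels–Alder addition of acrolein and 2-substituted acroleins to 1-oxygenated and other 1-substituted dienes under protonated oxazaborolidine catalysis, and 2-methyl-1-vinylcyclohexene-type dienes are known to give angular-methyl octalins in ordinary Diels–Alder reactions. Ring A is closed as a six-membered carbocycle by an intermolecular two-bond cycloaddition onto ring B, the former C4–C5 single bond becoming the tetrasubstituted alkene. The trans relation of O3 (at C3) to C14 (at C10) follows from the diene geometry, silyloxy outside (E) and methyl inside (ring-enforced), the cis relation of the formyl group at C2 to O3 from the endo mode, and the absolute configuration of all three centres from the catalyst-shielded face of acrolein. The step needs ortho regioselectivity, secured because the silyloxy donor makes C10 the nucleophilic terminus and C10 also meets the unsubstituted CH2 of acrolein, sufficient reactivity, helped by C15, which clashes with C14 in the transoid rotamer and so raises the share of the cisoid one, and endo selectivity, favoured by Lewis-acid activation. Because an exo approach to the same acrolein face uses the opposite diene face and would end in the antipodal C3/C10 series once C2 is cleared, the exo aldehyde is removed by chromatography on neutral silica before step 7, any Z isomer of 7 (two inside groups) staying unreacted.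

Step 7
Reactants: 9 2α-formyl adduct (diastereomerically pure)
Product: 10 3α-(tert-butyldimethylsilyloxy)-8,8-(ethylenedioxy)-11,12,13-trinoreudesm-4-ene (10β-methyl)
Conditions: RhCl(PPh3)3 (1.1 equiv), toluene, 110 °C
Reagents that add atoms: none
Why: Tsuji–Wilkinson decarbonylation: oxidative addition of the formyl C–H bond to monovalent rhodium, extrusion of CO into the coordination sphere and C–H reductive elimination from trivalent rhodium replace CHO by H under neutral conditions that leave the β-silyloxy group, the ketal, the tetrasubstituted alkene and the centres C3 and C10 untouched.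

Step 8
Reactants: 10 ketal silyl ether
Product: 11 3α-(tert-butyldimethylsilyloxy)-11,12,13-trinoreudesm-4-en-8-one
Conditions: pyridinium p-toluenesulfonate (cat.), acetone–H2O, 55 °C
Reagents that add atoms: water, O
Why: Acid-catalysed ketal hydrolysis under buffered conditions that a secondary tert-butyldimethylsilyl ether tolerates; the alkene cannot move into conjugation because it is γ,δ to the new carbonyl group on one side and shut off by quaternary C10 on the other.

Step 9
Reactants: 11 C8 ketone; 12 methyl bromoacetate
Product: 14 methyl 3α-(tert-butyldimethylsilyloxy)-8-oxo-13-noreudesm-4-en-12-oate (7β arm and H-7α), via keto ester epimers 13 (not isolated)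
Conditions: LiN(i-Pr)2, THF, −78 °C; 12, DMPU, −78 → −20 °C; then NaOMe (cat.), MeOH, rt
Reagents that add atoms: none
Why: Kinetic enolate alkylation: the amide base takes a proton from C7 and not from the neopentyl-type C9 next to quaternary C10, and methoxide-catalysed epimerisation of the enolisable C7 centre then moves the acetate arm into the equatorial 7β position of the ring B chair, whose axial β site at C10 is held by C14.

Step 10
Reactants: 14 7β keto ester
Product: 16 3α-(tert-butyldimethylsilyloxy)-13-noreudesm-4-en-8β,12-olide (cis-fused γ-lactone; H-7 and H-8 both α), via hydroxy ester 15 (not isolated)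
Conditions: LiBH(s-Bu)3, THF, −78 °C → rt
Reagents that add atoms: none
Why: Diastereoselective ketone reduction by a bulky borohydride followed by lactonisation: hydride arrives along the equatorial trajectory on the α face because the β face of C8 is closed by the syn-axial C14 methyl, and the axial 8β-alkoxide so formed attacks the neighbouring 7β ester arm to close the cis-fused γ-lactone.

Step 11
Reactants: 16 cis-lactone
Product: 19 3α-(tert-butyldimethylsilyloxy)eudesma-4,11(13)-dien-8β,12-olide, via Mannich base 17 (not isolated), via methiodide 18 (not isolated)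
Conditions: LiN(i-Pr)2, THF, −78 °C; [CH2=NMe2]I, −78 °C → rt; MeI, THF, rt; aq. NaHCO3, CH2Cl2, rt
Reagents that add atoms: N,N-dimethylmethyleneiminium iodide, C=[N+](C)C.[I-]; iodomethane, CI (its atoms stay in 18 only)
Why: α-Methylenation of a lactone by Mannich reaction of its enolate with the preformed iminium salt, N-methylation and E1cB (Hofmann-type) elimination: C11 carries the only acidic protons of 16, and its transient stereocentre disappears with the loss of NMe3.

Step 12
Reactants: 19 α-methylene lactone
Product: 21 methyl 3α-(tert-butyldimethylsilyloxy)-8β-hydroxyeudesma-4,11(13)-dien-12-oate, via potassium carboxylate 20 (not isolated)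
Conditions: KOH (1.1 equiv), THF–H2O, rt; evaporate; MeI, DMF, 0 °C → rt
Reagents that add atoms: potassium hydroxide, [K+].[OH-]; iodomethane, CI
Why: Saponification and SN2 O-alkylation of the carboxylate: hydroxide attacks the strained lactone carbonyl, the acrylate anion formed is a poor Michael acceptor, and methylating the salt without ever acidifying it avoids the free hydroxy acid that would close again, C7 and C8 being untouched since the C8–O bond is not broken.

Step 13
Reactants: 21 hydroxy ester (unchromatographed)
Product: 22 methyl 8β-acetoxy-3α-(tert-butyldimethylsilyloxy)eudesma-4,11(13)-dien-12-oate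
Conditions: Ac2O, 4-(dimethylamino)pyridine (cat.), pyridine, 0 °C → rt
Reagents that add atoms: acetic anhydride, CC(=O)OC(C)=O
Why: Acylation under nucleophilic catalysis by 4-(dimethylamino)pyridine acetylates the axial 8β-hydroxyl group of the freshly prepared hydroxy ester faster than the conjugated and therefore sluggish methyl ester can relactonise.

Step 14
Reactants: 22 acetate silyl ether
Product: 23 methyl 8β-acetoxy-3α-hydroxyeudesma-4,11(13)-dien-12-oate
Conditions: HF·pyridine, THF, 0 °C → rt
Reagents that add atoms: none
Why: Fluoride-induced desilylation driven by the strong Si–F bond, run with the weakly acidic HF·pyridine rather than a basic fluoride so that the acetate, the methyl ester and the acrylate are not touched and C3 keeps its configuration because only the O–Si bond breaks.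

Step 15
Reactants: 23 3α-alcohol; 24 angelic acid, (Z)-2-methylbut-2-enoic acid
Product: 26 methyl 8β-acetoxy-3α-angeloyloxyeudesma-4,11(13)-dien-12-oate, via mixed anhydride 25 (not isolated)
Conditions: 24, 2,4,6-Cl3C6H2COCl, NEt3, toluene, rt; then 23, 80 °C
Reagents that add atoms: 2,4,6-trichlorobenzoyl chloride, O=C(Cl)c1c(Cl)cc(Cl)cc1Cl (its atoms stay in 25 only)
Why: Yamaguchi-type mixed-anhydride esterification: the alcohol attacks the unhindered angeloyl carbonyl of 25, and omitting nucleophilic pyridine catalysts shuts off the addition–elimination pathway that turns angelates into tiglates, so the Z geometry and the C3 configuration (C–O bond untouched) are kept.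

Step 16
Reactants: 26 Δ4 angelate
Product: 27 methyl 8β-acetoxy-3α-angeloyloxy-5α-hydroperoxyeudesma-4(15),11(13)-dien-12-oate (target)
Conditions: O2, 5,10,15,20-tetraphenylporphyrin (cat.), hν (visible), CH2Cl2, −20 °C; no reductive work-up
Reagents that add atoms: oxygen, O=O
Why: Schenck ene reaction: singlet oxygen picks the only electron-rich alkene (tetrasubstituted C4=C5, the acrylate and the angelate being electron-poor) and approaches on the α face opposite the axial C14 methyl, where only the C15–H bonds can align with the π system (the 3α site holds the ester, whose withdrawing effect also disfavours C4–O bonding, and H-6α is equatorial and lies near the nodal plane), so oxygen binds to C5, which becomes the 5α-hydroperoxide centre, and the double bond moves to C4=C15.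

Compound list
1 | ethyl 2-methyl-4-oxocyclohex-2-ene-1-carboxylate (Hagemann's ester, racemic) | CCOC(=O)C1CCC(=O)C=C1C | starting material
2 | ethyl 7-methyl-1,4-dioxaspiro[4.5]dec-7-ene-8-carboxylate | CCOC(=O)C1=C(C)CC2(CC1)OCCO2 | intermediate
3 | N-methoxy-N,7-dimethyl-1,4-dioxaspiro[4.5]dec-7-ene-8-carboxamide | CON(C)C(=O)C1=C(C)CC2(CC1)OCCO2 | intermediate
4 | 1-(7-methyl-1,4-dioxaspiro[4.5]dec-7-en-8-yl)ethan-1-one | CC(=O)C1=C(C)CC2(CC1)OCCO2 | intermediate
5 | 2-methyl-2-(7-methyl-1,4-dioxaspiro[4.5]dec-7-en-8-yl)oxirane (racemic) | CC1(CO1)C3=C(C)CC2(CC3)OCCO2 | intermediate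
6 | 2-(7-methyl-1,4-dioxaspiro[4.5]dec-7-en-8-yl)propanal (racemic) | CC(C=O)C1=C(C)CC2(CC1)OCCO2 | intermediate
7 | (E)-tert-butyldimethyl{[2-(7-methyl-1,4-dioxaspiro[4.5]dec-7-en-8-yl)prop-1-en-1-yl]oxy}silane | CC1=C(/C(C)=C/O[Si](C)(C)C(C)(C)C)CCC2(C1)OCCO2 | intermediate
8 | acrolein | C=CC=O | starting material
9 | 3α-(tert-butyldimethylsilyloxy)-8,8-(ethylenedioxy)-11,12,13-trinoreudesm-4-ene-2α-carbaldehyde | C1CC2=C(C)[C@H](O[Si](C)(C)C(C)(C)C)[C@H](C=O)C[C@]2(C)CC13OCCO3 | intermediate
10 | 3α-(tert-butyldimethylsilyloxy)-8,8-(ethylenedioxy)-11,12,13-trinoreudesm-4-ene | C1CC2=C(C)[C@H](O[Si](C)(C)C(C)(C)C)CC[C@]2(C)CC13OCCO3 | intermediate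
11 | 3α-(tert-butyldimethylsilyloxy)-11,12,13-trinoreudesm-4-en-8-one | O=C1CCC2=C(C)[C@H](O[Si](C)(C)C(C)(C)C)CC[C@]2(C)C1 | intermediate
12 | methyl bromoacetate | COC(=O)CBr | starting material
13 | methyl 3α-(tert-butyldimethylsilyloxy)-8-oxo-13-noreudesm-4-en-12-oate, C7 epimers | COC(=O)CC1CC2=C(C)[C@H](O[Si](C)(C)C(C)(C)C)CC[C@]2(C)CC1=O | intermediate
14 | methyl 3α-(tert-butyldimethylsilyloxy)-8-oxo-13-noreudesm-4-en-12-oate (7β arm) | COC(=O)C[C@H]1CC2=C(C)[C@H](O[Si](C)(C)C(C)(C)C)CC[C@]2(C)CC1=O | intermediate
15 | methyl 3α-(tert-butyldimethylsilyloxy)-8β-hydroxy-13-noreudesm-4-en-12-oate | COC(=O)C[C@H]1CC2=C(C)[C@H](O[Si](C)(C)C(C)(C)C)CC[C@]2(C)C[C@H]1O | intermediate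
16 | 3α-(tert-butyldimethylsilyloxy)-13-noreudesm-4-en-8β,12-olide | O=C1C[C@H]2CC3=C(C)[C@H](O[Si](C)(C)C(C)(C)C)CC[C@]3(C)C[C@H]2O1 | intermediate
17 | 13-(dimethylamino)-3α-(tert-butyldimethylsilyloxy)eudesm-4-en-8β,12-olide (C11 epimers) | O=C1C(CN(C)C)[C@H]2CC3=C(C)[C@H](O[Si](C)(C)C(C)(C)C)CC[C@]3(C)C[C@H]2O1 | intermediate
18 | 13-(trimethylammonio)-3α-(tert-butyldimethylsilyloxy)eudesm-4-en-8β,12-olide iodide | O=C1C(C[N+](C)(C)C)[C@H]2CC3=C(C)[C@H](O[Si](C)(C)C(C)(C)C)CC[C@]3(C)C[C@H]2O1.[I-] | intermediate
19 | 3α-(tert-butyldimethylsilyloxy)eudesma-4,11(13)-dien-8β,12-olide | O=C1C(=C)[C@H]2CC3=C(C)[C@H](O[Si](C)(C)C(C)(C)C)CC[C@]3(C)C[C@H]2O1 | intermediate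
20 | potassium 3α-(tert-butyldimethylsilyloxy)-8β-hydroxyeudesma-4,11(13)-dien-12-oate | C=C(C(=O)[O-])[C@H]1CC2=C(C)[C@H](O[Si](C)(C)C(C)(C)C)CC[C@]2(C)C[C@H]1O.[K+] | intermediate
21 | methyl 3α-(tert-butyldimethylsilyloxy)-8β-hydroxyeudesma-4,11(13)-dien-12-oate | C=C(C(=O)OC)[C@H]1CC2=C(C)[C@H](O[Si](C)(C)C(C)(C)C)CC[C@]2(C)C[C@H]1O | intermediate
22 | methyl 8β-acetoxy-3α-(tert-butyldimethylsilyloxy)eudesma-4,11(13)-dien-12-oate | C=C(C(=O)OC)[C@H]1CC2=C(C)[C@H](O[Si](C)(C)C(C)(C)C)CC[C@]2(C)C[C@H]1OC(C)=O | intermediate
23 | methyl 8β-acetoxy-3α-hydroxyeudesma-4,11(13)-dien-12-oate | C=C(C(=O)OC)[C@H]1CC2=C(C)[C@H](O)CC[C@]2(C)C[C@H]1OC(C)=O | intermediate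
24 | angelic acid, (Z)-2-methylbut-2-enoic acid | C/C=C(/C)C(=O)O | starting material
25 | angelic 2,4,6-trichlorobenzoic anhydride | C/C=C(/C)C(=O)OC(=O)c1c(Cl)cc(Cl)cc1Cl | intermediate
26 | methyl 8β-acetoxy-3α-angeloyloxyeudesma-4,11(13)-dien-12-oate | C=C(C(=O)OC)[C@H]1CC2=C(C)[C@H](OC(=O)/C(C)=C\C)CC[C@]2(C)C[C@H]1OC(C)=O | intermediate
27 | methyl 8β-acetoxy-3α-angeloyloxy-5α-hydroperoxyeudesma-4(15),11(13)-dien-12-oate | C=C(C(=O)OC)[C@H]1C[C@@]2(OO)C(=C)[C@H](OC(=O)/C(C)=C\C)CC[C@]2(C)C[C@H]1OC(C)=O | target

Total step count: 16. Longest linear sequence: 16 steps (1 → 27); 8, 12 and 24 are bought and enter directly.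

Steps most likely to fail

**Step 6.**
- The cycloaddition may be slow because the inside methyl crowds the cisoid rotamer.
- The strongly acidic catalyst may cause protodesilylation of the enol ether or opening of the ketal.
- A stepwise Michael-type pathway may loosen the O3/C14 relation.
- Incomplete endo preference or weak face discrimination would lower the optical purity after C2 is cleared.
- Epimerisation at C2 before the exo isomer is removed would have the same effect.

Fallback: absolute control by a catalyst is given up in favour of a resolution. Setting out from 7 and 8, the two are combined without any Lewis acid (toluene, 2,6-di-tert-butyl-4-methylphenol, sealed tube, 110 °C, or CH2Cl2 at about 12 kbar) to the racemic 2-formyl adduct F1. Its endo and exo isomers are equally useful, since both converge once C2 is cleared. RhCl(PPh3)3 in hot toluene gives the racemic silyl ether F2, and Bu4NF in THF gives the racemic 3α-alcohol F3. Esterification with (S)-2-methoxy-2-phenylacetic acid (dicyclohexylcarbodiimide, 4-(dimethylamino)pyridine) gives two diastereomers that are separated by chromatography or crystallisation: the wanted 3α,10β-configured mandelate F4 and the unwanted antipodal-core mandelate F5. K2CO3 in MeOH frees the enantiopure 3α-alcohol F6, and t-BuMe2SiCl with imidazole comes back to the route at 10.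

**Step 12.** Hydroxide may add in a conjugate sense to the methylene lactone. The larger risk is reclosure of the lactone during alkylation, concentration or the following acetylation, because the hydroxy ester is the less stable partner of that equilibrium.

Fallback: the oxidation level of C12 is lowered so that no γ-hydroxy ester is ever present. Setting out from 19, i-Bu2AlH (CH2Cl2, −78 → 0 °C) gives the 8β,12-diol F7, and Ac2O in pyridine with 4-(dimethylamino)pyridine gives the 8β,12-diacetate F8. K2CO3 in MeOH at 0 °C cleaves only the unhindered primary allylic acetate to the 12-hydroxy 8β-acetate F9. MnO2 in CH2Cl2 then gives the 2-substituted enal F10, Pinnick oxidation (NaClO2, NaH2PO4, 2-methylbut-2-ene, t-BuOH–H2O) gives the acrylic acid F11, and Me3SiCHN2 in toluene–MeOH comes back to the route at 22.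

**Step 16.** Singlet oxygen may attack the β face, or react sluggishly because the axial 3α-ester crowds the α face. Either would erode facial selectivity, and long irradiation would invite decomposition of the allylic hydroperoxide.

Fallback: the oxygenation is moved in front of the esterification, so that a hydrogen bond as well as steric bias steers the reagent. Setting out from 23, photooxygenation in a non-polar medium (O2, 5,10,15,20-tetraphenylporphyrin, hν, CH2Cl2 or CCl4) uses the conformationally locked, pseudo-axial 3α-hydroxyl group as a hydrogen-bond donor for the incoming oxygen on the α face. It should give the 3α-hydroxy 5α-hydroperoxide F12. The more acidic and less hindered OOH group is capped selectively (Et3SiCl, imidazole, CH2Cl2, −40 °C) as the triethylsilyl peroxide F13. The 3α-alcohol is esterified through 25 as in step 15 to the angelate silyl peroxide F14, and HF·pyridine releases the hydroperoxide, which comes back to the route at 27.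

Further compounds
F1 | step 6 | racemic 3α-(tert-butyldimethylsilyloxy)-8,8-(ethylenedioxy)-11,12,13-trinoreudesm-4-ene-2-carbaldehyde, C2 epimers, both enantiomers written | C1CC2=C(C)[C@H](O[Si](C)(C)C(C)(C)C)C(C=O)C[C@]2(C)CC13OCCO3.C1CC2=C(C)[C@@H](O[Si](C)(C)C(C)(C)C)C(C=O)C[C@@]2(C)CC13OCCO3
F2 | step 6 | racemate of 10, both enantiomers written | C1CC2=C(C)[C@H](O[Si](C)(C)C(C)(C)C)CC[C@]2(C)CC13OCCO3.C1CC2=C(C)[C@@H](O[Si](C)(C)C(C)(C)C)CC[C@@]2(C)CC13OCCO3
F3 | step 6 | racemic 8,8-(ethylenedioxy)-11,12,13-trinoreudesm-4-en-3α-ol, both enantiomers written | C1CC2=C(C)[C@H](O)CC[C@]2(C)CC13OCCO3.C1CC2=C(C)[C@@H](O)CC[C@@]2(C)CC13OCCO3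
F4 | step 6 | 8,8-(ethylenedioxy)-11,12,13-trinoreudesm-4-en-3α-yl (S)-2-methoxy-2-phenylacetate (wanted diastereomer) | C1CC2=C(C)[C@H](OC(=O)[C@@H](OC)c4ccccc4)CC[C@]2(C)CC13OCCO3
F5 | step 6 | (S)-2-methoxy-2-phenylacetate of the antipodal alcohol (unwanted diastereomer) | C1CC2=C(C)[C@@H](OC(=O)[C@@H](OC)c4ccccc4)CC[C@@]2(C)CC13OCCO3
F6 | step 6 | enantiopure 8,8-(ethylenedioxy)-11,12,13-trinoreudesm-4-en-3α-ol | C1CC2=C(C)[C@H](O)CC[C@]2(C)CC13OCCO3
F7 | step 12 | 3α-(tert-butyldimethylsilyloxy)eudesma-4,11(13)-diene-8β,12-diol | C=C(CO)[C@H]1CC2=C(C)[C@H](O[Si](C)(C)C(C)(C)C)CC[C@]2(C)C[C@H]1O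
F8 | step 12 | 8β,12-diacetoxy-3α-(tert-butyldimethylsilyloxy)eudesma-4,11(13)-diene | C=C(COC(C)=O)[C@H]1CC2=C(C)[C@H](O[Si](C)(C)C(C)(C)C)CC[C@]2(C)C[C@H]1OC(C)=O
F9 | step 12 | 8β-acetoxy-3α-(tert-butyldimethylsilyloxy)eudesma-4,11(13)-dien-12-ol | C=C(CO)[C@H]1CC2=C(C)[C@H](O[Si](C)(C)C(C)(C)C)CC[C@]2(C)C[C@H]1OC(C)=O
F10 | step 12 | 8β-acetoxy-3α-(tert-butyldimethylsilyloxy)eudesma-4,11(13)-dien-12-al | C=C(C=O)[C@H]1CC2=C(C)[C@H](O[Si](C)(C)C(C)(C)C)CC[C@]2(C)C[C@H]1OC(C)=O
F11 | step 12 | 8β-acetoxy-3α-(tert-butyldimethylsilyloxy)eudesma-4,11(13)-dien-12-oic acid | C=C(C(=O)O)[C@H]1CC2=C(C)[C@H](O[Si](C)(C)C(C)(C)C)CC[C@]2(C)C[C@H]1OC(C)=O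
F12 | step 16 | methyl 8β-acetoxy-5α-hydroperoxy-3α-hydroxyeudesma-4(15),11(13)-dien-12-oate | C=C(C(=O)OC)[C@H]1C[C@@]2(OO)C(=C)[C@H](O)CC[C@]2(C)C[C@H]1OC(C)=O
F13 | step 16 | methyl 8β-acetoxy-3α-hydroxy-5α-(triethylsilylperoxy)eudesma-4(15),11(13)-dien-12-oate | C=C(C(=O)OC)[C@H]1C[C@@]2(OO[Si](CC)(CC)CC)C(=C)[C@H](O)CC[C@]2(C)C[C@H]1OC(C)=O
F14 | step 16 | methyl 8β-acetoxy-3α-angeloyloxy-5α-(triethylsilylperoxy)eudesma-4(15),11(13)-dien-12-oate | C=C(C(=O)OC)[C@H]1C[C@@]2(OO[Si](CC)(CC)CC)C(=C)[C@H](OC(=O)/C(C)=C\C)CC[C@]2(C)C[C@H]1OC(C)=O
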